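## Structural features

- The target is an indane: a cyclopentane (C1, C2, C3, C3a, C7a) fused to resorcinol ring A, numbered so that C1 bears the 4-hydroxyphenyl group, C7a lies next to C1, C3a next to C3, and the ring A hydroxyls sit at C5 and C7.
- C2 carries a 3,5-dihydroxyphenyl group and C3 carries the carbinol carbon C8, which bears a second 4-hydroxyphenyl group.
- Four stereocentres are contiguous: C1 (R), C2 (S), C3 (R) on the ring, all trans, and C8 (S) outside it.
- C8 is a para-hydroxybenzylic alcohol: acid ionises it to a quinone methide or benzylic cation, which epimerises C8 or is captured by the neighbouring resorcinol ring, and it is also open to benzylic hydrogenolysis.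
- The six phenols are oxidisable.
- The real difficulty is stereochemical: the C3/C8 pair has the syn relationship of a homopropargylic alcohol and must be set together with two ring relationships, without a cation ever forming at C1 or C8.
- The key step exploits that C1–C2–C3 is a three-atom tether between C7a and C3a. A 1,6-diyne with its alkynes on C1 and C3 closes the cyclopentane and ring A together, with a two-carbon alkyne supplying C5–C6 and boron on the alkyne carbons C7 and C5 standing in for the meta oxygens. Because only sp2 carbons are formed, all four stereocentres can be made on an open chain.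

## Logic of the disconnections

**20 back to 17.** The four benzyl C–O bonds, the Si–O bond at C8 and the C5–O and C7–O bonds are cut, the last two being traced back to C–B bonds. Ipso oxidation of boron fixes the ring A oxygen pattern at the moment the ring is made, and 17 is a neutral compound that cannot ionise at C8. The forward steps must avoid acid throughout, and hydrogenolysis must stop before the C8–O bond is touched.

**17 back to 15 and 16.** C3a–C7a, C4–C5 and C6–C7 are cut. Two rings and three bonds are removed in one step with no stereocentre involved, leaving an acyclic diyne and a two-carbon alkyne. The forward step must favour cross-coupling over self-trimerisation and must place the boron of 16 at C5, meta to the boron already on C7.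

**15 back to 13 and 4.** The Si–O bond and then C3–C8 are cut.
- The C3/C8 pair is a syn homopropargylic alcohol, so the bond is made by an open, Lewis-acid-promoted addition of the allenyltin unit in 13.
- A closed transition state (allenylzinc or allenylindium) would give the anti alcohol, which is the C8 epimer of what is needed.
- The allene also stores the C3 alkyne in a form without an acidic C(sp)–H, which is what makes the next disconnection possible.
- The forward step needs full transfer of the allene axis to C3, syn topicity toward the aldehyde face, and survival of the alkynyl boronate under BF3.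

**13 back to 10.** The C7–B bond is cut. Alkynyl boronates are labile toward water, base and silica, and a lithium acetylide cannot be made next to an aldehyde, so boron is introduced as late as the differentiation of the two alkynes allows. In 10 the alkyne on C1 is the only terminal alkyne, so deprotonation is unambiguous. The base must leave the allenyltin unit alone.

**10 back to 7 and 5, through 9 and 8.** The C–Sn bond is cut with transposition to a C3–Cl bond, then C3–Cl to C3–O, then C3–C3a. This reduces the axially chiral allene to a carbinol stereocentre and the carbinol to an aldehyde. It requires a stereospecific anti SN2′ displacement, clean inversion in the chlorination, and useful 1,2-induction from C2 in the acetylide addition.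

**7 back to 3 and 6.** C1–C2 is cut. Both aryl-bearing stereocentres and the C1 alkyne arise in one catalytic step from an achiral aldehyde and a racemic propargylic alcohol. The forward step needs control of the enamine face, syn selectivity, and an α-aryl aldehyde that does not epimerise before it is used.

**3 back to 1, and 6 back to 4 and 5.** C2–C3 and C1–C7a are cut, a one-carbon homologation and an acetylide addition. Neither makes a lasting stereocentre.

## Other disconnections considered

**Alternative 1:** The cut is C1–C7a alone.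
- Forward step: a chiral phosphoric acid opens one of the two enantiotopic benzylic C–O bonds of the meso oxolane A1 to a para-quinone methide at C1. The 3,5-bis(benzyloxy)phenyl ring on C3 then closes on it through its ortho carbon, giving A2 with C8 still oxygenated.
- In favour: C2, C3 and C8 are already present in A1 without any asymmetric step, one catalyst sets the absolute configuration of all four centres, ring A never needs its oxygens installed, and A2 is one hydrogenolysis from 20. On step economy and on the endgame this alternative is clearly better than the chosen plan.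
- Against: the reaction runs through the very cation that the target cannot tolerate and keeps a free para-hydroxybenzylic alcohol at C8 in acid. Re-closure of the oxolane would scramble C1 and erode the desymmetrisation. Ionisation at C8 would invite a second ring closure onto the C2 aryl group or C8 epimerisation. Discrimination of enantiotopic C–O bonds in a tetraaryl oxolane is a demanding request of the catalyst, and A1 is one of several diastereomers.
- Comparison: both plans place C1 trans to C2, but here by steric preference in a cation, whereas the chosen plan sets it under kinetic control in neutral media. The chosen plan is the safer on the integrity of C8.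

**Alternative 2:** The cut removes four bonds of ring A (C3a–C4, C4–C5, C6–C7, C7–C7a).
- Forward step: irradiation of the cyclopentenyl diazoketone A3 gives a vinylketene by photochemical Wolff rearrangement. It adds to the siloxyalkyne A4, and ring opening, six-electron closure and tautomerisation give the resorcinol monosilyl ether A5.
- In favour: the meta relationship of the two oxygens is dictated by the mechanism, which is equal to or better than the steric meta selectivity of the chosen key step. The oxygens arrive as oxygen, so the sequence after the key step is one step shorter.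
- Against: A3 must already be a cyclopentene carrying C1, C2, C3 and C8. Its C1–H is allylic and benzylic and its C3–H is the γ-position of the enone, so both are open to epimerisation or double-bond migration. Making A3 needs a long sequence of its own, and diazo chemistry with photolysis and heating adds hazard.
- Comparison: it forms four bonds and one ring, whereas the chosen step forms three bonds and two rings from an open chain. The chosen plan is more convergent and likely shorter overall.

**Alternative 3:** The cut is C3–C3a.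
- Forward step: bromine–lithium exchange on the aryl bromide A6 with an alkyllithium gives an aryllithium that opens the trans epoxide at C3 in a 5-exo mode with inversion, releasing the C8 alkoxide and giving A7.
- In favour: C3 and C8 come from a reagent-controlled Shi epoxidation of an E alkene, which is a better-established way to this pair than an allenyltin addition. A7 is one hydrogenolysis from 20 and ring A is brought in intact. On the C3/C8 pair and on the endgame this alternative is better.
- Against: A6 needs C1 as a diarylmethine stereocentre with two different electron-rich aryl groups next to C2, which is hard to set and doubly benzylic, hence acidic toward the alkyllithium. Six benzyl ethers must survive the exchange. An electron-rich aryl epoxide is prone to lithium-salt-induced rearrangement and to 6-endo attack at the benzylic C8.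
- Comparison: a polar organolithium step forming one bond and one ring, against a neutral catalytic step forming three bonds and two rings. Step counts are probably comparable, but the chosen plan puts less at risk in its key step.

Key step: step 10

Assumption (remark on the chemistry): the acetylide addition to aldehyde 7 is taken to follow the Felkin–Anh model with the aryl group on C2 as the large substituent, which gives the (3S) alcohol 8. The route is written for that outcome, and the opposite outcome is covered by a fallback.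

## Route

Step 1
Reactants: 1 3,5-bis(benzyloxy)benzaldehyde
Product: 3 2-[3,5-bis(benzyloxy)phenyl]acetaldehyde, via enol ether 2 (not isolated)
Conditions: MeOCH2PPh3Cl, KOtBu, THF, 0 °C to rt; then 2 M HCl, THF, rt
Reagents that add atoms: (methoxymethyl)triphenylphosphonium chloride, COC[P+](c1ccccc1)(c1ccccc1)c1ccccc1.[Cl-]; water, O
Why: Wittig methoxymethylenation gives the enol ether, and its acid hydrolysis should deliver the one-carbon-homologated arylacetaldehyde; no stereocentre is formed and the aldehyde is used promptly.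

Step 2
Reactants: 4 4-(benzyloxy)benzaldehyde; 5 ethynylmagnesium bromide
Product: 6 rac-1-[4-(benzyloxy)phenyl]prop-2-yn-1-ol
Conditions: THF, 0 °C
Reagents that add atoms: none
Why: Plain 1,2-addition of an alkynyl Grignard reagent to an aromatic aldehyde; the racemate suffices because this carbinol centre is erased when the ruthenium allenylidene forms in step 3.

Step 3
Reactants: 3 2-[3,5-bis(benzyloxy)phenyl]acetaldehyde; 6 rac-1-[4-(benzyloxy)phenyl]prop-2-yn-1-ol
Product: 7 (2R,3S)-3-[4-(benzyloxy)phenyl]-2-[3,5-bis(benzyloxy)phenyl]pent-4-ynal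
Conditions: [Cp*RuCl(μ-SMe)]2 (5 mol%), NH4BF4 (10 mol%), (R)-2-{bis[3,5-bis(trifluoromethyl)phenyl](trimethylsilyloxy)methyl}pyrrolidine (10 mol%), toluene, rt
Reagents that add atoms: none
Why: Cooperative propargylic alkylation: the thiolate-bridged diruthenium complex turns 6 into a ruthenium allenylidene with loss of water, the secondary amine turns 3 into an E enamine, and C–C bond formation at the allenylidene γ-carbon sets C2 and C1 of the target. The diaryl(silyloxy)methyl group shields one enamine face, which by analogy with other enamine α-functionalisations should give 2R with the R amine; the syn isomer (3S) is the one needed, the relative topicity is less well controlled, and the anti isomer is removed by chromatography before the aldehyde is used at once.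

Step 4
Reactants: 7 (2R,3S)-3-[4-(benzyloxy)phenyl]-2-[3,5-bis(benzyloxy)phenyl]pent-4-ynal; 5 ethynylmagnesium bromide
Product: 8 (3S,4R,5S)-5-[4-(benzyloxy)phenyl]-4-[3,5-bis(benzyloxy)phenyl]hepta-1,6-diyn-3-ol
Conditions: 5 (3 equiv), CeCl3, THF, −78 °C, inverse addition of 7
Reagents that add atoms: none
Why: The organocerium acetylide is weakly basic and should add without enolising the α-aryl aldehyde; Felkin–Anh attack anti to the aryl group on the α-carbon, past the α-hydrogen, should favour the 3S carbinol. The terminal alkyne of 7 is merely deprotonated by the excess reagent and returns on work-up.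

Step 5
Reactants: 8 (3S,4R,5S)-5-[4-(benzyloxy)phenyl]-4-[3,5-bis(benzyloxy)phenyl]hepta-1,6-diyn-3-ol
Product: 9 (3R,4R,5S)-5-[4-(benzyloxy)phenyl]-4-[3,5-bis(benzyloxy)phenyl]-3-chlorohepta-1,6-diyne
Conditions: PPh3, N-chlorosuccinimide (premixed), THF, −20 °C to rt
Reagents that add atoms: N-chlorosuccinimide, O=C1CCC(=O)N1Cl
Why: Appel-type chlorination: chloride displaces the oxyphosphonium group by SN2 with inversion, which turns the Felkin carbinol into the 3R propargylic chloride needed for the next step; the conditions are neutral and spare benzyl ethers and alkynes.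

Step 6
Reactants: 9 (3R,4R,5S)-5-[4-(benzyloxy)phenyl]-4-[3,5-bis(benzyloxy)phenyl]-3-chlorohepta-1,6-diyne
Product: 10 tributyl{(aS,4R,5S)-5-[4-(benzyloxy)phenyl]-4-[3,5-bis(benzyloxy)phenyl]hepta-1,2-dien-6-yn-1-yl}stannane
Conditions: Bu3SnH, LiN(iPr)2, THF, −78 °C; CuBr·SMe2; then 9, −78 °C
Reagents that add atoms: tributylstannane, CCCC[SnH](CCCC)CCCC
Why: The stannylcopper reagent attacks the alkyne terminus anti to the departing chloride (SN2′ displacement of a propargylic electrophile), which converts the C3 centre into the aS allene axis. The remote terminal alkyne should be inert to this lower-order stannylcopper reagent at −78 °C.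

Step 7
Reactants: 10 tributyl{(aS,4R,5S)-5-[4-(benzyloxy)phenyl]-4-[3,5-bis(benzyloxy)phenyl]hepta-1,2-dien-6-yn-1-yl}stannane
Product: 13 2-{(3R,4R,aS)-3-[4-(benzyloxy)phenyl]-4-[3,5-bis(benzyloxy)phenyl]-7-(tributylstannyl)hepta-5,6-dien-1-yn-1-yl}-4,4,5,5-tetramethyl-1,3,2-dioxaborolane, via lithium acetylide 11 (not isolated), via lithium alkynylborate 12 (not isolated)
Conditions: LiN(iPr)2 (1.0 equiv), THF, −78 °C; iPrOBpin; HCl in Et2O (1.0 equiv), −78 °C to rt; filtration, no aqueous work-up
Reagents that add atoms: 2-isopropoxy-4,4,5,5-tetramethyl-1,3,2-dioxaborolane, CC(C)OB1OC(C)(C)C(C)(C)O1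
Why: With the C3 alkyne stored as the allene, the C1 alkyne holds the only acidic C(sp)–H, so deprotonation, capture by the borate ester as an ate complex and release with one equivalent of anhydrous acid should give the alkynyl pinacol boronate at C7 only. The amide base avoids tin–lithium exchange, and the crude boronate is carried on without chromatography.

Step 8
Reactants: 13 2-{(3R,4R,aS)-3-[4-(benzyloxy)phenyl]-4-[3,5-bis(benzyloxy)phenyl]-7-(tributylstannyl)hepta-5,6-dien-1-yn-1-yl}-4,4,5,5-tetramethyl-1,3,2-dioxaborolane; 4 4-(benzyloxy)benzaldehyde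
Product: 14 (1S,2R,3S,4R)-1,4-bis[4-(benzyloxy)phenyl]-3-[3,5-bis(benzyloxy)phenyl]-2-ethynyl-6-(4,4,5,5-tetramethyl-1,3,2-dioxaborolan-2-yl)hex-5-yn-1-ol
Conditions: BF3·OEt2, CH2Cl2, −78 °C; then aq. NaHCO3 at −78 °C
Reagents that add atoms: none
Why: Marshall-type allenylstannane propargylation through an open transition state: the BF3-activated aldehyde is attacked by the allene carbon remote from tin, anti to the C–Sn bond, so the axis is transferred to C3 (net retention relative to the chloride of 9) and the terminal C3 alkyne is released. The acyclic arrangement that keeps the aldehyde aryl group away from the allene substituent gives the syn alcohol, which sets C8 as S. The allenylstannane is far more nucleophilic than the alkoxyarene rings, and a cold quench prevents ionisation of the benzylic BF3 alkoxide.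

Step 9
Reactants: 14 (1S,2R,3S,4R)-1,4-bis[4-(benzyloxy)phenyl]-3-[3,5-bis(benzyloxy)phenyl]-2-ethynyl-6-(4,4,5,5-tetramethyl-1,3,2-dioxaborolan-2-yl)hex-5-yn-1-ol
Product: 15 tert-butyl{[(1S,2R,3S,4R)-1,4-bis[4-(benzyloxy)phenyl]-3-[3,5-bis(benzyloxy)phenyl]-2-ethynyl-6-(4,4,5,5-tetramethyl-1,3,2-dioxaborolan-2-yl)hex-5-yn-1-yl]oxy}dimethylsilane
Conditions: TBSOTf, 2,6-lutidine, CH2Cl2, −78 to 0 °C
Reagents that add atoms: tert-butyldimethylsilyl trifluoromethanesulfonate, CC(C)(C)[Si](C)(C)OS(=O)(=O)C(F)(F)F
Why: Silylation of a hindered secondary alcohol with a silyl triflate and a hindered base; the conditions are non-nucleophilic and anhydrous, so the alkynyl boronate and all four stereocentres should be untouched.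

Step 10
Reactants: 15 tert-butyl{[(1S,2R,3S,4R)-1,4-bis[4-(benzyloxy)phenyl]-3-[3,5-bis(benzyloxy)phenyl]-2-ethynyl-6-(4,4,5,5-tetramethyl-1,3,2-dioxaborolan-2-yl)hex-5-yn-1-yl]oxy}dimethylsilane; 16 2-ethynyl-4,4,5,5-tetramethyl-1,3,2-dioxaborolane
Product: 17 (1R,2S,3R)-1-[4-(benzyloxy)phenyl]-2-[3,5-bis(benzyloxy)phenyl]-3-{(S)-[4-(benzyloxy)phenyl][(tert-butyldimethylsilyl)oxy]methyl}-5,7-bis(4,4,5,5-tetramethyl-1,3,2-dioxaborolan-2-yl)indane
Conditions: 16 (3 equiv), Cp*RuCl(cod) (10 mol%), 1,2-dichloroethane, rt, slow addition of 15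
Reagents that add atoms: none
Why: Loss of cod frees the divalent ruthenium fragment Cp*RuCl, which binds both alkynes of 15 and couples them oxidatively to a bicyclic ruthenacyclopentadiene; this forms C3a–C7a and closes the cyclopentane by tethered oxidative cyclisation, helped by the three substituents on the C1–C2–C3 tether. Alkyne 16 then coordinates and inserts, and reductive elimination forms C4–C5 and C6–C7, closing benzene ring A and returning the catalyst; the closest known reaction type is the Cp*RuCl-catalysed [2+2+2] cycloaddition of 1,6-diynes with terminal alkynes and alkynylboronates. No stereocentre is made, and the neutral conditions at room temperature should leave C1, C2, C3, C8, the silyl ether and both C–B bonds alone. Two selectivities are needed. Cross-coupling over self-trimerisation is secured by adding 15 slowly to an excess of 16. Regioselectivity follows from the ruthenacycle: the boron-bearing carbon of 16 bonds to the unsubstituted α-carbon C4 and stays away from the boryl-bearing α-carbon C7, so boron ends at C5, meta to C7; any ortho isomer would be removed after step 11.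

Step 11
Reactants: 17 (1R,2S,3R)-1-[4-(benzyloxy)phenyl]-2-[3,5-bis(benzyloxy)phenyl]-3-{(S)-[4-(benzyloxy)phenyl][(tert-butyldimethylsilyl)oxy]methyl}-5,7-bis(4,4,5,5-tetramethyl-1,3,2-dioxaborolan-2-yl)indane
Product: 18 (1R,2S,3R)-1-[4-(benzyloxy)phenyl]-2-[3,5-bis(benzyloxy)phenyl]-3-{(S)-[4-(benzyloxy)phenyl][(tert-butyldimethylsilyl)oxy]methyl}indane-5,7-diol
Conditions: 30% H2O2, aq. NaOH, THF, 0 °C
Reagents that add atoms: hydrogen peroxide, OO
Why: Ipso oxidation of both aryl boronates: hydroperoxide adds to boron, the aryl group migrates from boron to oxygen at the same carbon, and hydrolysis gives the phenols at C5 and C7; benzyl and silyl ethers are stable to cold aqueous base.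

Step 12
Reactants: 18 (1R,2S,3R)-1-[4-(benzyloxy)phenyl]-2-[3,5-bis(benzyloxy)phenyl]-3-{(S)-[4-(benzyloxy)phenyl][(tert-butyldimethylsilyl)oxy]methyl}indane-5,7-diol
Product: 19 (1R,2S,3R)-1-[4-(benzyloxy)phenyl]-2-[3,5-bis(benzyloxy)phenyl]-3-{(S)-[4-(benzyloxy)phenyl](hydroxy)methyl}indane-5,7-diol
Conditions: Bu4NF, THF, 0 °C to rt
Reagents that add atoms: none
Why: Fluoride cleaves the Si–O bond without acid, so the C8–O bond is not ionised and C8 keeps its configuration; the para oxygen of that aryl group is still benzylated, so no quinone methide can form.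

Step 13
Reactants: 19 (1R,2S,3R)-1-[4-(benzyloxy)phenyl]-2-[3,5-bis(benzyloxy)phenyl]-3-{(S)-[4-(benzyloxy)phenyl](hydroxy)methyl}indane-5,7-diol
Product: 20 (1R,2S,3R)-2-(3,5-dihydroxyphenyl)-3-[(S)-hydroxy(4-hydroxyphenyl)methyl]-1-(4-hydroxyphenyl)indane-5,7-diol
Conditions: H2 (1 atm), Pd/C, EtOAc–MeOH, rt, stopped at full debenzylation
Reagents that add atoms: none
Why: Hydrogenolysis of the four aryl benzyl ethers under neutral conditions; aryl benzyl ethers cleave much faster than a secondary benzylic alcohol in the absence of acid, so C8–OH should survive if the reaction is stopped in time.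

## Compound list

1 | 3,5-bis(benzyloxy)benzaldehyde | O=Cc1cc(OCc2ccccc2)cc(OCc2ccccc2)c1 | starting material
2 | 1,3-bis(benzyloxy)-5-(2-methoxyethenyl)benzene (E/Z mixture, not isolated) | COC=Cc1cc(OCc2ccccc2)cc(OCc2ccccc2)c1 | intermediate
3 | 2-[3,5-bis(benzyloxy)phenyl]acetaldehyde | O=CCc1cc(OCc2ccccc2)cc(OCc2ccccc2)c1 | intermediate
4 | 4-(benzyloxy)benzaldehyde | O=Cc1ccc(OCc2ccccc2)cc1 | starting material
5 | ethynylmagnesium bromide | C#C[Mg]Br | starting material
6 | rac-1-[4-(benzyloxy)phenyl]prop-2-yn-1-ol | OC(C#C)c1ccc(OCc2ccccc2)cc1 | intermediate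
7 | (2R,3S)-3-[4-(benzyloxy)phenyl]-2-[3,5-bis(benzyloxy)phenyl]pent-4-ynal | c4ccccc4COc1ccc(cc1)[C@H](C#C)[C@H](c2cc(OCc4ccccc4)cc(OCc4ccccc4)c2)C=O | intermediate
8 | (3S,4R,5S)-5-[4-(benzyloxy)phenyl]-4-[3,5-bis(benzyloxy)phenyl]hepta-1,6-diyn-3-ol | c4ccccc4COc1ccc(cc1)[C@H](C#C)[C@H](c2cc(OCc4ccccc4)cc(OCc4ccccc4)c2)[C@@H](C#C)O | intermediate
9 | (3R,4R,5S)-5-[4-(benzyloxy)phenyl]-4-[3,5-bis(benzyloxy)phenyl]-3-chlorohepta-1,6-diyne | c4ccccc4COc1ccc(cc1)[C@H](C#C)[C@H](c2cc(OCc4ccccc4)cc(OCc4ccccc4)c2)[C@H](C#C)Cl | intermediate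
10 | tributyl{(aS,4R,5S)-5-[4-(benzyloxy)phenyl]-4-[3,5-bis(benzyloxy)phenyl]hepta-1,2-dien-6-yn-1-yl}stannane (P helicity of the allene) | c4ccccc4COc1ccc(cc1)[C@H](C#C)[C@H](c2cc(OCc4ccccc4)cc(OCc4ccccc4)c2)C([H])=[C@@]=C([H])[Sn](CCCC)(CCCC)CCCC | intermediate
11 | lithium acetylide of 10 (C≡C–Li in place of the terminal C≡C–H, stereochemistry as in 10; not isolated) | c4ccccc4COc1ccc(cc1)[C@H](C#C[Li])[C@H](c2cc(OCc4ccccc4)cc(OCc4ccccc4)c2)C([H])=[C@@]=C([H])[Sn](CCCC)(CCCC)CCCC | intermediate
12 | lithium alkynyl(isopropoxy)(pinacolato)borate formed from 11 (ate complex, stereochemistry as in 10; not isolated) | c4ccccc4COc1ccc(cc1)[C@H](C#C[B-]5(OC(C)C)OC(C)(C)C(C)(C)O5)[C@H](c2cc(OCc4ccccc4)cc(OCc4ccccc4)c2)C([H])=[C@@]=C([H])[Sn](CCCC)(CCCC)CCCC.[Li+] | intermediate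
13 | 2-{(3R,4R,aS)-3-[4-(benzyloxy)phenyl]-4-[3,5-bis(benzyloxy)phenyl]-7-(tributylstannyl)hepta-5,6-dien-1-yn-1-yl}-4,4,5,5-tetramethyl-1,3,2-dioxaborolane | c4ccccc4COc1ccc(cc1)[C@H](C#CB5OC(C)(C)C(C)(C)O5)[C@H](c2cc(OCc4ccccc4)cc(OCc4ccccc4)c2)C([H])=[C@@]=C([H])[Sn](CCCC)(CCCC)CCCC | intermediate
14 | (1S,2R,3S,4R)-1,4-bis[4-(benzyloxy)phenyl]-3-[3,5-bis(benzyloxy)phenyl]-2-ethynyl-6-(4,4,5,5-tetramethyl-1,3,2-dioxaborolan-2-yl)hex-5-yn-1-ol | c4ccccc4COc1ccc(cc1)[C@H](C#CB5OC(C)(C)C(C)(C)O5)[C@H](c2cc(OCc4ccccc4)cc(OCc4ccccc4)c2)[C@H](C#C)[C@H](O)c2ccc(OCc4ccccc4)cc2 | intermediate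
15 | tert-butyl{[(1S,2R,3S,4R)-1,4-bis[4-(benzyloxy)phenyl]-3-[3,5-bis(benzyloxy)phenyl]-2-ethynyl-6-(4,4,5,5-tetramethyl-1,3,2-dioxaborolan-2-yl)hex-5-yn-1-yl]oxy}dimethylsilane (the 1,6-diyne precursor; C1 R, C2 S, C3 R, C8 S in target numbering) | c4ccccc4COc1ccc(cc1)[C@H](C#CB5OC(C)(C)C(C)(C)O5)[C@H](c2cc(OCc4ccccc4)cc(OCc4ccccc4)c2)[C@H](C#C)[C@H](O[Si](C)(C)C(C)(C)C)c2ccc(OCc4ccccc4)cc2 | intermediate
16 | 2-ethynyl-4,4,5,5-tetramethyl-1,3,2-dioxaborolane | C#CB1OC(C)(C)C(C)(C)O1 | starting material
17 | (1R,2S,3R)-1-[4-(benzyloxy)phenyl]-2-[3,5-bis(benzyloxy)phenyl]-3-{(S)-[4-(benzyloxy)phenyl][(tert-butyldimethylsilyl)oxy]methyl}-5,7-bis(4,4,5,5-tetramethyl-1,3,2-dioxaborolan-2-yl)indane | c4ccccc4COc1ccc([C@@H]2c3c(B5OC(C)(C)C(C)(C)O5)cc(B5OC(C)(C)C(C)(C)O5)cc3[C@H]([C@H](O[Si](C)(C)C(C)(C)C)c3ccc(OCc4ccccc4)cc3)[C@H]2c2cc(OCc4ccccc4)cc(OCc4ccccc4)c2)cc1 | intermediate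
18 | (1R,2S,3R)-1-[4-(benzyloxy)phenyl]-2-[3,5-bis(benzyloxy)phenyl]-3-{(S)-[4-(benzyloxy)phenyl][(tert-butyldimethylsilyl)oxy]methyl}indane-5,7-diol | c4ccccc4COc1ccc([C@@H]2c3c(O)cc(O)cc3[C@H]([C@H](O[Si](C)(C)C(C)(C)C)c3ccc(OCc4ccccc4)cc3)[C@H]2c2cc(OCc4ccccc4)cc(OCc4ccccc4)c2)cc1 | intermediate
19 | (1R,2S,3R)-1-[4-(benzyloxy)phenyl]-2-[3,5-bis(benzyloxy)phenyl]-3-{(S)-[4-(benzyloxy)phenyl](hydroxy)methyl}indane-5,7-diol | c4ccccc4COc1ccc([C@@H]2c3c(O)cc(O)cc3[C@H]([C@H](O)c3ccc(OCc4ccccc4)cc3)[C@H]2c2cc(OCc4ccccc4)cc(OCc4ccccc4)c2)cc1 | intermediate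
20 | (1R,2S,3R)-2-(3,5-dihydroxyphenyl)-3-[(S)-hydroxy(4-hydroxyphenyl)methyl]-1-(4-hydroxyphenyl)indane-5,7-diol (indane numbered as in "Structural features") | Oc1ccc([C@@H]2c3c(O)cc(O)cc3[C@H]([C@H](O)c3ccc(O)cc3)[C@H]2c2cc(O)cc(O)c2)cc1 | target

## Step count and least certain steps

Total: 13 steps. Longest linear sequence: 12 steps (steps 1 and 3 to 13; step 2 is a one-step branch).

**Step 10 (key step).**
- What may go wrong: oxidative cyclisation may be slow at the boryl-substituted, crowded terminus, so that protodeboronation of the alkynyl boronate and self-trimerisation of the diyne overtake the cross-coupling. Leakage to the ortho regioisomer is a second concern.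
- Fallback: the C7 substituent is carried as a halogen through the cycloaddition and exchanged for boron on the arene. The fallback sets out from 10. Deprotonation with LiN(iPr)2 and quench with 1,2-dibromotetrachloroethane give the bromoalkyne F1. Addition to 4 with BF3·OEt2 gives the alcohol F2, and TBSOTf with 2,6-lutidine gives the silyl ether F3. Cycloaddition of F3 with 16 under Cp*RuCl(cod) gives the aryl bromide F4, with bromine at C7 and boron at C5. Miyaura borylation (B2pin2, Pd(dppf)Cl2, KOAc, dioxane) returns to the route at 17.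

**Step 3.**
- What may go wrong: modest syn/anti selectivity at the allenylidene carbon, and epimerisation at C2 of the α-aryl aldehyde by the amine catalyst during reaction or isolation.
- Fallback: the aldehyde is not isolated. The fallback sets out from 3 and 6 under the same catalysts. The crude mixture is reduced in the flask with NaBH4 to the configurationally stable alcohol F5, whose diastereomers are separated. Dess–Martin oxidation immediately before step 4 returns to the route at 7.

**Step 4.**
- What may go wrong: low or reversed facial selectivity, because the two α-substituents on C2 are of similar size, and enolisation of the aldehyde.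
- Fallback: the other epimer is made useful by changing the activation from inversion to retention. The fallback sets out from 7. The 3R alcohol F6 is separated and converted with MsCl and Et3N into the mesylate F7, which has the same configuration at C3 as chloride 9. The stannylcopper reagent of step 6 then returns to the route at 10.

**Step 8.**
- What may go wrong: erosion of syn selectivity with an aromatic aldehyde and a crowded allene, ionisation of the benzylic BF3 alkoxide on warming, and loss of the alkynyl boronate during isolation.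
- Fallback: C8 is corrected by inversion and its oxygen is carried as an ester. The fallback sets out from 13 and 4. If the C8 epimer F8 predominates, Mitsunobu esterification with 4-nitrobenzoic acid (PPh3, diisopropyl azodicarboxylate) inverts C8 to the ester F9. F9 takes the place of 15 in the cycloaddition with 16 and gives the indane F10. H2O2 with aqueous NaOH then oxidises both boronates and saponifies the ester, returning to the route at 19.

**Step 13.**
- What may go wrong: over-reduction. Once the para oxygen is freed, C8–OH is a para-hydroxybenzylic alcohol, and its C–O bond may be hydrogenolysed along with the benzyl ethers.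
- Fallback: the order of the last two steps is reversed. The fallback sets out from 18. Hydrogenolysis (H2, Pd/C, EtOAc) with C8 still silylated gives the hexaphenol silyl ether F11. Buffered fluoride (Bu4NF with AcOH, THF) returns to the route at 20.

## Further compounds

F1 | step 10 | tributyl{(aS,4R,5R)-5-[4-(benzyloxy)phenyl]-4-[3,5-bis(benzyloxy)phenyl]-7-bromohepta-1,2-dien-6-yn-1-yl}stannane | c4ccccc4COc1ccc(cc1)[C@H](C#CBr)[C@H](c2cc(OCc4ccccc4)cc(OCc4ccccc4)c2)C([H])=[C@@]=C([H])[Sn](CCCC)(CCCC)CCCC
F2 | step 10 | (1S,2R,3S,4R)-1,4-bis[4-(benzyloxy)phenyl]-3-[3,5-bis(benzyloxy)phenyl]-6-bromo-2-ethynylhex-5-yn-1-ol | c4ccccc4COc1ccc(cc1)[C@H](C#CBr)[C@H](c2cc(OCc4ccccc4)cc(OCc4ccccc4)c2)[C@H](C#C)[C@H](O)c2ccc(OCc4ccccc4)cc2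
F3 | step 10 | tert-butyldimethylsilyl ether of F2 | c4ccccc4COc1ccc(cc1)[C@H](C#CBr)[C@H](c2cc(OCc4ccccc4)cc(OCc4ccccc4)c2)[C@H](C#C)[C@H](O[Si](C)(C)C(C)(C)C)c2ccc(OCc4ccccc4)cc2
F4 | step 10 | (1R,2S,3R)-1-[4-(benzyloxy)phenyl]-2-[3,5-bis(benzyloxy)phenyl]-3-{(S)-[4-(benzyloxy)phenyl][(tert-butyldimethylsilyl)oxy]methyl}-7-bromo-5-(4,4,5,5-tetramethyl-1,3,2-dioxaborolan-2-yl)indane | c4ccccc4COc1ccc([C@@H]2c3c(Br)cc(B5OC(C)(C)C(C)(C)O5)cc3[C@H]([C@H](O[Si](C)(C)C(C)(C)C)c3ccc(OCc4ccccc4)cc3)[C@H]2c2cc(OCc4ccccc4)cc(OCc4ccccc4)c2)cc1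
F5 | step 3 | (2R,3S)-3-[4-(benzyloxy)phenyl]-2-[3,5-bis(benzyloxy)phenyl]pent-4-yn-1-ol | c4ccccc4COc1ccc(cc1)[C@H](C#C)[C@H](c2cc(OCc4ccccc4)cc(OCc4ccccc4)c2)CO
F6 | step 4 | (3R,4R,5S)-5-[4-(benzyloxy)phenyl]-4-[3,5-bis(benzyloxy)phenyl]hepta-1,6-diyn-3-ol | c4ccccc4COc1ccc(cc1)[C@H](C#C)[C@H](c2cc(OCc4ccccc4)cc(OCc4ccccc4)c2)[C@H](C#C)O
F7 | step 4 | (3R,4R,5S)-5-[4-(benzyloxy)phenyl]-4-[3,5-bis(benzyloxy)phenyl]hepta-1,6-diyn-3-yl methanesulfonate | c4ccccc4COc1ccc(cc1)[C@H](C#C)[C@H](c2cc(OCc4ccccc4)cc(OCc4ccccc4)c2)[C@H](C#C)OS(C)(=O)=O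
F8 | step 8 | (1R,2R,3S,4R)-1,4-bis[4-(benzyloxy)phenyl]-3-[3,5-bis(benzyloxy)phenyl]-2-ethynyl-6-(4,4,5,5-tetramethyl-1,3,2-dioxaborolan-2-yl)hex-5-yn-1-ol | c4ccccc4COc1ccc(cc1)[C@H](C#CB5OC(C)(C)C(C)(C)O5)[C@H](c2cc(OCc4ccccc4)cc(OCc4ccccc4)c2)[C@H](C#C)[C@@H](O)c2ccc(OCc4ccccc4)cc2
F9 | step 8 | (1S,2R,3S,4R)-1,4-bis[4-(benzyloxy)phenyl]-3-[3,5-bis(benzyloxy)phenyl]-2-ethynyl-6-(4,4,5,5-tetramethyl-1,3,2-dioxaborolan-2-yl)hex-5-yn-1-yl 4-nitrobenzoate | c4ccccc4COc1ccc(cc1)[C@H](C#CB5OC(C)(C)C(C)(C)O5)[C@H](c2cc(OCc4ccccc4)cc(OCc4ccccc4)c2)[C@H](C#C)[C@H](OC(=O)c3ccc(cc3)[N+](=O)[O-])c2ccc(OCc4ccccc4)cc2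
F10 | step 8 | (S)-[4-(benzyloxy)phenyl]{(1R,2S,3R)-1-[4-(benzyloxy)phenyl]-2-[3,5-bis(benzyloxy)phenyl]-5,7-bis(4,4,5,5-tetramethyl-1,3,2-dioxaborolan-2-yl)indan-3-yl}methyl 4-nitrobenzoate (substituents placed on the indane as in 17) | c4ccccc4COc1ccc([C@@H]2c3c(B5OC(C)(C)C(C)(C)O5)cc(B5OC(C)(C)C(C)(C)O5)cc3[C@H]([C@H](OC(=O)c3ccc(cc3)[N+](=O)[O-])c3ccc(OCc4ccccc4)cc3)[C@H]2c2cc(OCc4ccccc4)cc(OCc4ccccc4)c2)cc1
F11 | step 13 | (1R,2S,3R)-3-{(S)-[(tert-butyldimethylsilyl)oxy](4-hydroxyphenyl)methyl}-2-(3,5-dihydroxyphenyl)-1-(4-hydroxyphenyl)indane-5,7-diol | Oc1ccc([C@@H]2c3c(O)cc(O)cc3[C@H]([C@H](O[Si](C)(C)C(C)(C)C)c3ccc(O)cc3)[C@H]2c2cc(O)cc(O)c2)cc1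
A1 | alternative 1 | meso-3,4-bis[3,5-bis(benzyloxy)phenyl]-2,5-bis(4-hydroxyphenyl)oxolane (2,3-trans, 3,4-cis, 4,5-trans) | O1[C@@H](c2ccc(O)cc2)[C@H](c2cc(OCc3ccccc3)cc(OCc3ccccc3)c2)[C@H](c2cc(OCc3ccccc3)cc(OCc3ccccc3)c2)[C@H]1c1ccc(O)cc1
A2 | alternative 1 | 20 with the four resorcinol oxygens benzylated | Oc1ccc([C@@H]2c3c(OCc4ccccc4)cc(OCc4ccccc4)cc3[C@H]([C@H](O)c3ccc(O)cc3)[C@H]2c2cc(OCc4ccccc4)cc(OCc4ccccc4)c2)cc1
A3 | alternative 2 | 2-diazo-1-(cyclopent-1-en-1-yl)ethanone carrying at ring C5 the (S)-[4-(benzyloxy)phenyl][(tert-butyldimethylsilyl)oxy]methyl group, at C4 the 3,5-bis(benzyloxy)phenyl group and at C3 the 4-(benzyloxy)phenyl group, configured as C3, C2, C1 and C8 of 20 | [N-]=[N+]=CC(=O)C1=C[C@@H](c2ccc(OCc3ccccc3)cc2)[C@H](c2cc(OCc3ccccc3)cc(OCc3ccccc3)c2)[C@H]1[C@H](O[Si](C)(C)C(C)(C)C)c1ccc(OCc2ccccc2)cc1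
A4 | alternative 2 | (triisopropylsilyloxy)ethyne | C#CO[Si](C(C)C)(C(C)C)C(C)C
A5 | alternative 2 | indane with free C7 phenol, C5 triisopropylsilyl ether, C8 tert-butyldimethylsilyl ether and four benzyl ethers | c4ccccc4COc1ccc([C@@H]2c3c(O)cc(O[Si](C(C)C)(C(C)C)C(C)C)cc3[C@H]([C@H](O[Si](C)(C)C(C)(C)C)c3ccc(OCc4ccccc4)cc3)[C@H]2c2cc(OCc4ccccc4)cc(OCc4ccccc4)c2)cc1
A6 | alternative 3 | trans-2-[4-(benzyloxy)phenyl]-3-{2-[4-(benzyloxy)phenyl]-2-[2-bromo-4,6-bis(benzyloxy)phenyl]-1-[3,5-bis(benzyloxy)phenyl]ethyl}oxirane, with C1, C2 and C8 as in 20 and C3 inverted | c1ccc(COc2ccc(cc2)[C@H](c2c(Br)cc(OCc3ccccc3)cc2OCc2ccccc2)[C@H](c2cc(OCc3ccccc3)cc(OCc3ccccc3)c2)[C@H]2O[C@@H]2c2ccc(OCc3ccccc3)cc2)cc1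
A7 | alternative 3 | hexabenzyl ether of 20 with free C8 hydroxyl | c4ccccc4COc1ccc([C@@H]2c3c(OCc4ccccc4)cc(OCc4ccccc4)cc3[C@H]([C@H](O)c3ccc(OCc4ccccc4)cc3)[C@H]2c2cc(OCc4ccccc4)cc(OCc4ccccc4)c2)cc1
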